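**Retrosynthetic overview**

1. Honyucitrin is 5,7,4'-trihydroxy-3',5'-diprenylflavone and has no stereocentre. The last two operations are replacement of two ring A fluorides by allyloxide and removal of all three O-allyl groups with zerovalent palladium.
2. Structural feature: in ring A the three oxygen-bearing carbons C8a, C5 and C7 stand ortho, ortho and para to the C4 carbonyl, so each of their C–O bonds can be made by fluoride displacement on one symmetric 2,4,6-trifluorobenzoyl unit.
3. Key disconnection: C3–C4 (C-acylation of a methyl ketone enolate) and O1–C8a (intramolecular SNAr), leading back to 4-allyloxy-3,5-diprenylacetophenone and 2,4,6-trifluorobenzoyl chloride. Ring C is the only ring formed; rings A and B are bought as benzenes.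
4. The acetophenone is made from 4-hydroxyacetophenone by two O-allylation/Claisen rounds, double cross-metathesis with 2-methyl-2-butene and a final O-allylation; this replaces an unselective direct C-prenylation of the phenol.

Key step: step 7

Remark on the chemistry: prenyl means 3-methylbut-2-en-1-yl and flavone numbering is used (primed locants for ring B); in steps 5, 8 and 9 the same reaction runs at two or three sites in one flask, and the partly converted species, which form in no fixed order and are consumed, are not numbered, nor are the dienone tautomers of the Claisen steps.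

**Route**

Step 1
Reactants: 1 4-hydroxyacetophenone; 2 allyl bromide
Product: 3 4-allyloxyacetophenone
Conditions: K2CO3, acetone, reflux
Reagents that add atoms: allyl bromide (2), C=CCBr
Why: Williamson ether synthesis, in which the phenoxide is O-alkylated by a reactive allylic bromide in a polar aprotic medium.

Step 2
Reactants: 3 4-allyloxyacetophenone
Product: 4 3-allyl-4-hydroxyacetophenone
Conditions: N,N-diethylaniline, 200 °C
Reagents that add atoms: none
Why: Aromatic Claisen rearrangement, a [3,3] shift to the ortho carbon followed by tautomerization, with the para position blocked by the acetyl group so that only the ortho-allyl phenol can form.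

Step 3
Reactants: 4 3-allyl-4-hydroxyacetophenone; 2 allyl bromide
Product: 5 3-allyl-4-allyloxyacetophenone
Conditions: K2CO3, acetone, reflux
Reagents that add atoms: allyl bromide (2), C=CCBr
Why: Williamson ether synthesis on a phenol with one ortho substituent, which remains readily O-alkylated.

Step 4
Reactants: 5 3-allyl-4-allyloxyacetophenone
Product: 6 3,5-diallyl-4-hydroxyacetophenone
Conditions: N,N-diethylaniline, 200 °C
Reagents that add atoms: none
Why: Second aromatic Claisen rearrangement, which delivers the allyl group to the one free ortho carbon because the other ortho and the para positions are substituted.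

Step 5
Reactants: 6 3,5-diallyl-4-hydroxyacetophenone; 7 2-methyl-2-butene
Product: 8 4-hydroxy-3,5-diprenylacetophenone
Conditions: second-generation Grubbs catalyst RuCl2(=CHPh)(PCy3)(H2IMes) (5 mol %), 2-methyl-2-butene/CH2Cl2, 40 °C, sealed vessel
Reagents that add atoms: 2-methyl-2-butene (7), CC=C(C)C
Why: Olefin cross-metathesis of each terminal allyl group with a large excess of the trisubstituted alkene should give the prenyl groups with loss of propene, the excess alkene suppressing homodimerization and the free phenol and ketone being tolerated by the ruthenium carbene.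

Step 6
Reactants: 8 4-hydroxy-3,5-diprenylacetophenone; 2 allyl bromide
Product: 9 4-allyloxy-3,5-diprenylacetophenone
Conditions: K2CO3, DMF, 50 °C
Reagents that add atoms: allyl bromide (2), C=CCBr
Why: Williamson ether synthesis, in which DMF makes the hindered 2,6-disubstituted phenoxide reactive enough for clean O-allylation.

Step 7
Reactants: 9 4-allyloxy-3,5-diprenylacetophenone; 10 2,4,6-trifluorobenzoyl chloride
Product: 13 4'-allyloxy-5,7-difluoro-3',5'-diprenylflavone, via lithium enolate 11 (not isolated), via trifluorophenyl diketone 12 (not isolated)
Conditions: LiN(SiMe3)2 (2.2 equiv), THF, −78 °C; then 10 (1.0 equiv), −78 °C to rt; then K2CO3 (2 equiv, base reservoir), DMF, 80 °C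
Reagents that add atoms: none
Why: LiN(SiMe3)2 converts 9 into lithium enolate 11, whose carbon attacks the acid chloride to form C3–C4, and the second equivalent of base at once deprotonates the more acidic 1,3-diketone 12, which shields it from a second acylation. In DMF at 80 °C the diketonate oxygen on the ring B side adds to an ortho C–F carbon of the trifluorophenyl ring, the Meisenheimer adduct is stabilized by the adjacent carbonyl and the remaining fluorines, and loss of fluoride forms O1–C8a. The closest known reaction type is the base-mediated cyclization of 1-(2-halophenyl)-1,3-diketones to chromones and flavones, which has also been run in one pot from 2-fluorobenzoyl chlorides and ketone enolates. Ring C closes as a six-membered ring by intramolecular addition–elimination (SNAr) of an enolate oxygen at an aromatic carbon. No stereocentre is formed. The step needs C- over O-acylation, which the tightly coordinated lithium enolate in THF at −78 °C with excess base should secure, and ortho over para fluoride displacement, which the six-membered intramolecular geometry secures, while the two ortho fluorines of 10 are equivalent so either closure gives the same flavone.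

Step 8
Reactants: 13 4'-allyloxy-5,7-difluoro-3',5'-diprenylflavone; 14 allyl alcohol
Product: 15 5,7,4'-tris(allyloxy)-3',5'-diprenylflavone
Conditions: NaH (4 equiv), allyl alcohol (6 equiv), THF/DMF, 0 °C to 60 °C
Reagents that add atoms: allyl alcohol (14), C=CCO
Why: Two nucleophilic aromatic substitutions by sodium allyloxide at C7 (para to the C4 carbonyl) and C5 (ortho to it) should proceed because the first allyloxy group is meta to the second fluoride and so barely deactivates it, while alkoxide addition at C2 is reversible and returns the flavone.

Step 9
Reactants: 15 5,7,4'-tris(allyloxy)-3',5'-diprenylflavone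
Product: 16 honyucitrin (5,7,4'-trihydroxy-3',5'-diprenylflavone)
Conditions: Pd(PPh3)4 (5 mol %), morpholine (10 equiv), THF, rt; work-up with pH 5 phosphate buffer
Reagents that add atoms: none
Why: Tsuji–Trost deallylation, in which zerovalent palladium ionizes each aryl allyl ether to a phenoxide and an allylpalladium species that morpholine traps irreversibly, under neutral conditions that leave the prenyl alkenes and the flavone untouched.

**Compound list**

1 | 4-hydroxyacetophenone | CC(=O)c1ccc(O)cc1 | starting material
2 | allyl bromide | C=CCBr | starting material
3 | 4-allyloxyacetophenone | CC(=O)c1ccc(OCC=C)cc1 | intermediate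
4 | 3-allyl-4-hydroxyacetophenone | CC(=O)c1ccc(O)c(CC=C)c1 | intermediate
5 | 3-allyl-4-allyloxyacetophenone | CC(=O)c1ccc(OCC=C)c(CC=C)c1 | intermediate
6 | 3,5-diallyl-4-hydroxyacetophenone | CC(=O)c1cc(CC=C)c(O)c(CC=C)c1 | intermediate
7 | 2-methyl-2-butene | CC=C(C)C | starting material
8 | 4-hydroxy-3,5-diprenylacetophenone | CC(=O)c1cc(CC=C(C)C)c(O)c(CC=C(C)C)c1 | intermediate
9 | 4-allyloxy-3,5-diprenylacetophenone | CC(=O)c1cc(CC=C(C)C)c(OCC=C)c(CC=C(C)C)c1 | intermediate
10 | 2,4,6-trifluorobenzoyl chloride | O=C(Cl)c1c(F)cc(F)cc1F | starting material
11 | lithium enolate of 9 (lithium 1-[4-allyloxy-3,5-diprenylphenyl]ethenolate) | [Li+].[O-]C(=C)c1cc(CC=C(C)C)c(OCC=C)c(CC=C(C)C)c1 | intermediate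
12 | 1-(4-allyloxy-3,5-diprenylphenyl)-3-(2,4,6-trifluorophenyl)propane-1,3-dione (present in the flask as its enolate) | O=C(CC(=O)c1c(F)cc(F)cc1F)c1cc(CC=C(C)C)c(OCC=C)c(CC=C(C)C)c1 | intermediate
13 | 4'-allyloxy-5,7-difluoro-3',5'-diprenylflavone | C=CCOc1c(CC=C(C)C)cc(-c2cc(=O)c3c(F)cc(F)cc3o2)cc1CC=C(C)C | intermediate
14 | allyl alcohol | C=CCO | starting material
15 | 5,7,4'-tris(allyloxy)-3',5'-diprenylflavone | C=CCOc1c(CC=C(C)C)cc(-c2cc(=O)c3c(OCC=C)cc(OCC=C)cc3o2)cc1CC=C(C)C | intermediate
16 | honyucitrin, 5,7,4'-trihydroxy-3',5'-diprenylflavone | CC(C)=CCc1cc(-c2cc(=O)c3c(O)cc(O)cc3o2)cc(CC=C(C)C)c1O | target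

**Step count and risks**

Total step count: 9. Longest linear sequence: 9 steps, from 4-hydroxyacetophenone (1) to honyucitrin (16); compounds 2, 7, 10 and 14 are bought.

Steps most likely to fail:

Step 7. The enolate may be acylated on oxygen instead of carbon, the diketonate may be acylated a second time, or the fluoride displacement may stall. The fallback sets out from 9 and comes back to the route at 12. Enolate 11 (LiN(SiMe3)2, THF, −78 °C) would be added to purchased 2,4,6-trifluorobenzaldehyde (O=Cc1c(F)cc(F)cc1F), an electrophile that can be neither O-acylating nor over-acylating, to give racemic 1-(4-allyloxy-3,5-diprenylphenyl)-3-hydroxy-3-(2,4,6-trifluorophenyl)propan-1-one F1. Oxidation of the carbinol with Dess–Martin periodinane (CH2Cl2, NaHCO3, rt) would give diketone 12, which would then be closed to 13 with K2CO3 in DMF at 80 °C as in step 7.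

Step 8. The second fluoride displacement may stop short, or alkoxide attack at C2 may open ring C and lead on to retro-Claisen cleavage. The fallback sets out from 10 (with enolate 11 made from 9) and comes back at 15; it places the two allyloxy groups on ring A before ring closure. Acid chloride 10 would be treated with sodium allyloxide (NaH, allyl alcohol 14, 3 equiv, THF, 0 °C to rt), which first gives allyl 2,4,6-trifluorobenzoate F2 and then displaces the para and one ortho fluoride to give allyl 2,4-bis(allyloxy)-6-fluorobenzoate F3. Transesterification is degenerate with this alkoxide, and any isomer lacking an ortho fluorine would be removed by chromatography. Claisen condensation of enolate 11 with ester F3 (LiN(SiMe3)2, THF, rt to reflux) would give 1-(4-allyloxy-3,5-diprenylphenyl)-3-[2,4-bis(allyloxy)-6-fluorophenyl]propane-1,3-dione F4. Heating F4 with K2CO3 or Cs2CO3 in DMF at 100 °C would displace the remaining ortho fluoride and give 15 directly.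

Step 9. The allylpalladium intermediate may C-allylate the electron-rich ring A phenoxide at C6 or C8 in competition with the scavenger, or cleavage of the hindered 4'-O-allyl ether may remain incomplete. The fallback sets out from 15 and comes back at 16; it avoids any electrophilic allyl species. The three allyl ethers would be isomerized with hydrogen-activated [Ir(cod)(PMePh2)2]PF6 in THF at rt to 5,7,4'-tris[(E)-prop-1-enyloxy]-3',5'-diprenylflavone F5, the trisubstituted prenyl alkenes being expected to stay in place. The enol ethers would then be hydrolysed with dilute HCl (0.1 M) in aqueous acetone at rt, conditions expected to be too mild to cyclize the ortho-prenyl phenol, to give 16.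

**Further compounds**

F1 | step 7 | 1-(4-allyloxy-3,5-diprenylphenyl)-3-hydroxy-3-(2,4,6-trifluorophenyl)propan-1-one (racemic) | O=C(CC(O)c1c(F)cc(F)cc1F)c1cc(CC=C(C)C)c(OCC=C)c(CC=C(C)C)c1
F2 | step 8 | allyl 2,4,6-trifluorobenzoate | C=CCOC(=O)c1c(F)cc(F)cc1F
F3 | step 8 | allyl 2,4-bis(allyloxy)-6-fluorobenzoate | C=CCOC(=O)c1c(F)cc(OCC=C)cc1OCC=C
F4 | step 8 | 1-(4-allyloxy-3,5-diprenylphenyl)-3-[2,4-bis(allyloxy)-6-fluorophenyl]propane-1,3-dione | O=C(CC(=O)c1c(F)cc(OCC=C)cc1OCC=C)c1cc(CC=C(C)C)c(OCC=C)c(CC=C(C)C)c1
F5 | step 9 | 5,7,4'-tris[(E)-prop-1-enyloxy]-3',5'-diprenylflavone | C/C=C/Oc1c(CC=C(C)C)cc(-c2cc(=O)c3c(O/C=C/C)cc(O/C=C/C)cc3o2)cc1CC=C(C)C
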